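**Assumption:** 2-(1,3-oxazol-5-yl)acetic acid, 1-bromobutane-2,3-dione and 14-methylpentadecanoic acid are taken as catalogue chemicals; the acyl chain of the target SMILES is read as 14-methylpentadecanoyl (sixteen carbons).

## Retrosynthetic overview

1. The ester C(alkyl)–O bond is not made by acylating a protected polyol. It is made late by SN2 opening of a cis-2,3-epoxy alcohol with the free fatty acid, which inverts C2, frees the C3 hydroxyl and needs no protecting groups.
2. The C6 carbinol is made last, by 1,3-syn reduction of a C6 ketone directed by the C4 hydroxyl.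
3. The C4–C5 bond comes from a Felkin–Anh boron aldol of the bis-oxazolyl methyl ketone with (2R,3R)-2,3-epoxybutanal, so C4 is relayed from the oxirane.
4. The epoxy aldehyde comes from L-threonine (bromohydrin, then oxirane), so all four stereocentres descend from threonine.
5. Ring order: oxirane ring A (step 2), then the 2,4-disubstituted oxazole ring B by Blümlein–Lewy condensation (step 6; the 5-substituted oxazole ring C is bought), then ring A is opened in step 8.

## Route

**Step 1**
Reactants: 1 L-threonine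
Product: 4 (2S,3R)-2-bromo-3-hydroxybutanoic acid, via diazonium carboxylate 2 (not isolated), via alpha-lactone 3 (not isolated)
Conditions: NaNO2, KBr, 1.25 M aq. H2SO4, −5 → 23 °C
Reagents that add atoms: potassium bromide, [K+].[Br-]; sodium nitrite, [Na+].[O-]N=O (its nitrogen is held only in 2 and leaves as N2)
Why: Diazotisation of the α-amino acid with bromide capture runs with net retention (double inversion through the α-lactone, neighbouring-carboxylate participation), so C2 stays S and the untouched carbinol stays R.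

**Step 2**
Reactants: 4 (2S,3R)-2-bromo-3-hydroxybutanoic acid
Product: 5 potassium (2R,3R)-3-methyloxirane-2-carboxylate
Conditions: KOH (2.0 equiv), EtOH, −20 → 23 °C
Reagents that add atoms: potassium hydroxide, [K+].[OH-]
Why: Intramolecular Williamson etherification (bromohydrin to epoxide): the alkoxide displaces bromide by SN2 with inversion at C2, turning the threo bromohydrin into the cis-(2R,3R)-oxirane (ring A).

**Step 3**
Reactants: 5 potassium (2R,3R)-3-methyloxirane-2-carboxylate
Product: 6 methyl (2R,3R)-3-methyloxirane-2-carboxylate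
Conditions: MeI (1.5 equiv), DMF, 23 °C
Reagents that add atoms: iodomethane, CI
Why: Carboxylate O-alkylation (SN2 on MeI) under neutral conditions leaves the oxirane and both stereocentres untouched.

**Step 4**
Reactants: 6 methyl (2R,3R)-3-methyloxirane-2-carboxylate
Product: 8 (2R,3R)-3-methyloxirane-2-carbaldehyde, via aluminium hemiacetal 7 (not isolated)
Conditions: iBu2AlH (1.05 equiv), CH2Cl2, −78 °C; aq. KNaC4H4O6 work-up; dried CH2Cl2 solution used at once
Reagents that add atoms: diisobutylaluminium hydride, CC(C)C[AlH]CC(C)C (aluminium and isobutyl groups are held only in 7)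
Why: Partial reduction of an α-oxygenated ester stops at the chelated aluminium hemiacetal at −78 °C and gives the aldehyde on hydrolysis; the oxirane α-carbon does not enolise, so the cis configuration is kept.

**Step 5**
Reactants: 9 2-(1,3-oxazol-5-yl)acetic acid
Product: 11 2-(1,3-oxazol-5-yl)acetamide, via acyl imidazole 10 (not isolated)
Conditions: CDI (1.1 equiv), THF, 23 °C; then NH3 (7 M in MeOH), 0 → 23 °C
Reagents that add atoms: ammonia, N; 1,1'-carbonyldiimidazole, O=C(n1ccnc1)n1ccnc1 (its imidazolyl group is held only in 10)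
Why: Acyl imidazole activation followed by ammonolysis is a mild amide synthesis that the oxazole (ring C) tolerates.

**Step 6**
Reactants: 11 2-(1,3-oxazol-5-yl)acetamide; 12 1-bromobutane-2,3-dione
Product: 15 1-[2-(1,3-oxazol-5-ylmethyl)-1,3-oxazol-4-yl]ethan-1-one, via hydroxyoxazoline 13 (not isolated), via oxazoline trifluoroacetate 14 (not isolated)
Conditions: 12 (1.5 equiv), NaHCO3, THF, 60 °C; then (CF3CO)2O, 2,6-lutidine, 0 °C
Reagents that add atoms: trifluoroacetic anhydride, O=C(OC(=O)C(F)(F)F)C(F)(F)F (its trifluoroacetyl group is held only in 14)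
Why: Blümlein–Lewy (Hantzsch-type) oxazole synthesis: the amide oxygen is alkylated by the bromomethyl ketone, the nitrogen closes onto the adjacent carbonyl, and the 4-hydroxyoxazoline is dehydrated through its trifluoroacetate to ring B already carrying the 4-acetyl group.

**Step 7**
Reactants: 15 1-[2-(1,3-oxazol-5-ylmethyl)-1,3-oxazol-4-yl]ethan-1-one; 8 (2R,3R)-3-methyloxirane-2-carbaldehyde
Product: 18 (3S)-3-hydroxy-3-[(2S,3R)-3-methyloxiran-2-yl]-1-[2-(1,3-oxazol-5-ylmethyl)-1,3-oxazol-4-yl]propan-1-one, via boron enolate 16 (not isolated), via boron aldolate 17 (not isolated)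
Conditions: c-Hex2BCl (1.5 equiv), Et3N, Et2O, 0 °C; then 8 (1.5 equiv), −78 → −20 °C; then MeOH, pH 7 NaH2PO4/Na2HPO4 buffer, 30% H2O2, 0 °C
Reagents that add atoms: chlorodicyclohexylborane, ClB(C1CCCCC1)C1CCCCC1 (boron and cyclohexyl groups are held only in 16 and 17)
Why: Boron-mediated methyl ketone aldol addition: soft enolisation is selective for the acetyl group, and the enol borinate attacks the cis-epoxy aldehyde in the Felkin–Anh (Cornforth) sense, anti to the oxirane C–O bond, which sets the new carbinol as S (3,4-anti); the minor epimer is removed by chromatography.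

**Step 8**
Reactants: 18 (3S)-3-hydroxy-3-[(2S,3R)-3-methyloxiran-2-yl]-1-[2-(1,3-oxazol-5-ylmethyl)-1,3-oxazol-4-yl]propan-1-one; 19 14-methylpentadecanoic acid
Product: 21 (2S,3S,4S)-3,4-dihydroxy-6-oxo-6-[2-(1,3-oxazol-5-ylmethyl)-1,3-oxazol-4-yl]hexan-2-yl 14-methylpentadecanoate, via titanium alkoxide 20 (not isolated)
Conditions: Ti(OiPr)4 (1.5 equiv), 19 (1.5 equiv), CH2Cl2, 0 → 23 °C; 10% aq. tartaric acid work-up
Reagents that add atoms: titanium tetraisopropoxide, CC(C)O[Ti](OC(C)C)(OC(C)C)OC(C)C (titanium and isopropoxy groups are held only in 20)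
Why: Sharpless-type titanium-mediated opening of a 2,3-epoxy alcohol by a carboxylic acid: the titanium alkoxide of the carbinol activates the oxirane and the acid attacks the distal, less hindered methyl-bearing carbon by SN2 with inversion, which forms the ester C–O bond, sets C2 as S and frees the C3 hydroxyl with retention (S).

**Step 9**
Reactants: 21 (2S,3S,4S)-3,4-dihydroxy-6-oxo-6-[2-(1,3-oxazol-5-ylmethyl)-1,3-oxazol-4-yl]hexan-2-yl 14-methylpentadecanoate
Product: 23 (2S,3S,4S,6R)-3,4,6-trihydroxy-6-[2-(1,3-oxazol-5-ylmethyl)-1,3-oxazol-4-yl]hexan-2-yl 14-methylpentadecanoate, via diethylboron chelate 22 (not isolated)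
Conditions: Et2BOMe (2.2 equiv), THF/MeOH 4:1, −78 °C; NaBH4 (1.5 equiv), −78 °C; AcOH quench; MeOH co-evaporation
Reagents that add atoms: diethylmethoxyborane, CCB(CC)OC (boron and ethyl groups are held only in 22)
Why: Narasaka–Prasad reduction: the six-membered diethylboron chelate of the β-hydroxy ketone takes external hydride axially and gives the 1,3-syn diol, setting C6 as R and completing the target; the ester is inert to NaBH4 at −78 °C and the non-basic work-up avoids acyl migration.

## Compound list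

1 | L-threonine, (2S,3R)-2-amino-3-hydroxybutanoic acid | C[C@@H](O)[C@H](N)C(=O)O | starting material
2 | (2S,3R)-2-diazonio-3-hydroxybutanoate (diazonium carboxylate) | C[C@@H](O)[C@H]([N+]#N)C(=O)[O-] | intermediate
3 | (3R)-3-[(1R)-1-hydroxyethyl]oxiran-2-one (alpha-lactone) | C[C@@H](O)[C@H]1OC1=O | intermediate
4 | (2S,3R)-2-bromo-3-hydroxybutanoic acid | C[C@@H](O)[C@H](Br)C(=O)O | intermediate
5 | potassium (2R,3R)-3-methyloxirane-2-carboxylate (cis) | C[C@H]1O[C@H]1C(=O)[O-].[K+] | intermediate
6 | methyl (2R,3R)-3-methyloxirane-2-carboxylate | C[C@H]1O[C@H]1C(=O)OC | intermediate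
7 | diisobutylaluminium hemiacetal of 6, methoxy[(2R,3R)-3-methyloxiran-2-yl]methyl aluminate | C[C@H]1O[C@H]1C(OC)O[Al](CC(C)C)CC(C)C | intermediate
8 | (2R,3R)-3-methyloxirane-2-carbaldehyde (cis-2,3-epoxybutanal) | C[C@H]1O[C@H]1C=O | intermediate
9 | 2-(1,3-oxazol-5-yl)acetic acid | OC(=O)Cc1cnco1 | starting material
10 | 1-(1H-imidazol-1-yl)-2-(1,3-oxazol-5-yl)ethan-1-one (acyl imidazole) | O=C(Cc1cnco1)n1ccnc1 | intermediate
11 | 2-(1,3-oxazol-5-yl)acetamide | NC(=O)Cc1cnco1 | intermediate
12 | 1-bromobutane-2,3-dione | CC(=O)C(=O)CBr | starting material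
13 | 1-[4-hydroxy-2-(1,3-oxazol-5-ylmethyl)-4,5-dihydro-1,3-oxazol-4-yl]ethan-1-one (racemic hydroxyoxazoline) | CC(=O)C1(O)COC(Cc2cnco2)=N1 | intermediate
14 | 4-acetyl-2-(1,3-oxazol-5-ylmethyl)-4,5-dihydro-1,3-oxazol-4-yl trifluoroacetate | CC(=O)C1(OC(=O)C(F)(F)F)COC(Cc2cnco2)=N1 | intermediate
15 | 1-[2-(1,3-oxazol-5-ylmethyl)-1,3-oxazol-4-yl]ethan-1-one | CC(=O)c1coc(Cc2cnco2)n1 | intermediate
16 | dicyclohexylboron enolate of 15 | C=C(OB(C1CCCCC1)C2CCCCC2)c3coc(Cc4cnco4)n3 | intermediate
17 | dicyclohexylboron aldolate of 18 | C[C@H]1O[C@H]1[C@@H](OB(C2CCCCC2)C3CCCCC3)CC(=O)c4coc(Cc5cnco5)n4 | intermediate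
18 | (3S)-3-hydroxy-3-[(2S,3R)-3-methyloxiran-2-yl]-1-[2-(1,3-oxazol-5-ylmethyl)-1,3-oxazol-4-yl]propan-1-one | C[C@H]1O[C@H]1[C@@H](O)CC(=O)c1coc(Cc2cnco2)n1 | intermediate
19 | 14-methylpentadecanoic acid | CC(C)CCCCCCCCCCCCC(=O)O | starting material
20 | triisopropoxytitanium alkoxide of 18 | C[C@H]1O[C@H]1[C@@H](O[Ti](OC(C)C)(OC(C)C)OC(C)C)CC(=O)c1coc(Cc2cnco2)n1 | intermediate
21 | (2S,3S,4S)-3,4-dihydroxy-6-oxo-6-[2-(1,3-oxazol-5-ylmethyl)-1,3-oxazol-4-yl]hexan-2-yl 14-methylpentadecanoate | CC(C)CCCCCCCCCCCCC(=O)O[C@@H](C)[C@@H](O)[C@@H](O)CC(=O)c1coc(Cc2cnco2)n1 | intermediate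
22 | 4-O-diethylboryl chelate of 21 | CC(C)CCCCCCCCCCCCC(=O)O[C@@H](C)[C@@H](O)[C@@H](OB(CC)CC)CC(=O)c1coc(Cc2cnco2)n1 | intermediate
23 | (2S,3S,4S,6R)-3,4,6-trihydroxy-6-[2-(1,3-oxazol-5-ylmethyl)-1,3-oxazol-4-yl]hexan-2-yl 14-methylpentadecanoate (CNP0327583.1) | CC(C)CCCCCCCCCCCCC(=O)O[C@@H](C)[C@@H](O)[C@@H](O)C[C@@H](O)c1coc(Cc2cnco2)n1 | target

## Step count and risks

Total step count: 9. Longest linear sequence: 7 steps (1, 2, 3, 4, 7, 8, 9 from L-threonine).

**Step 8 is the most likely to fail.** The titanium alkoxide of a β-hydroxy ketone may undergo retro-aldol cleavage or dehydration, the acid may attack the wrong oxirane carbon, and the new ester may migrate to the neighbouring hydroxyl. The fallback sets out from 18 and changes both the order and the mode of opening. The ketone is reduced first under the conditions of step 9, through the diethylboron chelate F1, to the syn-diol epoxide F2. The 1,3-diol is tied up as the acetonide F3 (2-methoxypropene, pyridinium p-toluenesulfonate, CH2Cl2, 0 °C). The oxirane is then opened at the methyl-bearing carbon by caesium 14-methylpentadecanoate F4, made from 19 (3 equiv) and Cs2CO3 (0.5 equiv) in DMF at 80 °C. This is an SN2 opening with inversion at the less hindered carbon, buffered by the excess acid against acyl migration, and it gives the acetonide hydroxy ester F5. Removal of the acetonide with 80% aq. AcOH at 23 °C brings the sequence back to the route at 23.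

**Step 7 is the second risk.** The Felkin preference of the closed boron transition state may be modest, the small aldehyde 8 is volatile and water-soluble, and the oxazole nitrogens bind boron. The fallback sets out from 15, which is converted into the isolated trimethylsilyl enol ether F6 (Me3SiOTf, Et3N, CH2Cl2, 0 °C). A Mukaiyama aldol addition to 8 (BF3·OEt2, CH2Cl2, −78 °C) follows; it has an open transition state in which facial choice rests on the polar Felkin–Anh/Cornforth preference of the epoxy aldehyde alone. It gives the difluoroboron aldolate F7, which aq. NaHCO3 hydrolyses, and the sequence comes back to the route at 18.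

**Step 6 is the third risk.** 1-Bromobutane-2,3-dione is doubly electrophilic and can alkylate the oxazole nitrogen or the activated methylene, so the yield of the 4-acetyl oxazole may be low. The fallback sets out from 11, which is condensed with ethyl bromopyruvate (NaHCO3, dioxane, 100 °C) to ethyl 2-(1,3-oxazol-5-ylmethyl)-1,3-oxazole-4-carboxylate F8. Chloromagnesium methoxy(methyl)amide F9, made from MeNH(OMe)·HCl and iPrMgCl in THF at −20 °C, converts this ester into the Weinreb amide F10. MeMgBr (2.2 equiv, THF, −78 → 0 °C) then gives the methyl ketone, and the sequence comes back to the route at 15.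

## Further compounds

F1 | step 8 | 3-O-diethylboryl chelate of 18 | C[C@H]1O[C@H]1[C@@H](OB(CC)CC)CC(=O)c1coc(Cc2cnco2)n1
F2 | step 8 | (1S,3R)-1-[(2S,3R)-3-methyloxiran-2-yl]-3-[2-(1,3-oxazol-5-ylmethyl)-1,3-oxazol-4-yl]propane-1,3-diol | C[C@H]1O[C@H]1[C@@H](O)C[C@@H](O)c1coc(Cc2cnco2)n1
F3 | step 8 | acetonide of F2, 4-[(4R,6S)-2,2-dimethyl-6-[(2R,3R)-3-methyloxiran-2-yl]-1,3-dioxan-4-yl]-2-(1,3-oxazol-5-ylmethyl)-1,3-oxazole | C[C@H]1O[C@H]1[C@@H]2C[C@H](c3coc(Cc4cnco4)n3)OC(C)(C)O2
F4 | step 8 | caesium 14-methylpentadecanoate | CC(C)CCCCCCCCCCCCC(=O)[O-].[Cs+]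
F5 | step 8 | 4,6-O-isopropylidene acetal of 23, (1R,2S)-1-[(4S,6R)-2,2-dimethyl-6-[2-(1,3-oxazol-5-ylmethyl)-1,3-oxazol-4-yl]-1,3-dioxan-4-yl]-1-hydroxypropan-2-yl 14-methylpentadecanoate | CC(C)CCCCCCCCCCCCC(=O)O[C@@H](C)[C@@H](O)[C@@H]1C[C@H](c2coc(Cc3cnco3)n2)OC(C)(C)O1
F6 | step 7 | 2-(1,3-oxazol-5-ylmethyl)-4-[1-(trimethylsilyloxy)ethenyl]-1,3-oxazole | C=C(O[Si](C)(C)C)c1coc(Cc2cnco2)n1
F7 | step 7 | difluoroboron aldolate of 18 | C[C@H]1O[C@H]1[C@@H](OB(F)F)CC(=O)c1coc(Cc2cnco2)n1
F8 | step 6 | ethyl 2-(1,3-oxazol-5-ylmethyl)-1,3-oxazole-4-carboxylate | CCOC(=O)c1coc(Cc2cnco2)n1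
F9 | step 6 | chloromagnesium methoxy(methyl)amide | CON(C)[Mg]Cl
F10 | step 6 | N-methoxy-N-methyl-2-(1,3-oxazol-5-ylmethyl)-1,3-oxazole-4-carboxamide | CON(C)C(=O)c1coc(Cc2cnco2)n1
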